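**Retrosynthetic overview**

1. Locants are those of the bicyclo[3.3.1]nonane core: C1 (isobutyryl bridgehead), C2–C3–C4 (enolised 1,3-diketone, prenyl on C3), C5 (prenyl bridgehead), C6, C7 (prenyl; the only stereocentre carried through the route), C8 (gem-dimethyl), C9 (bridging ketone).
2. Key disconnection: C1–C9 and C4–C5 are cut together, which unfolds the bicycle into the open-chain active ester 23, an acyclic 3,5-dioxo ester used as a mixture of C1/C3/C5 epimers.
3. Enabling feature: the ring C1–C2–C3–C4–C5–C9 is a folded polyketide trione. C9 and C4 are acyl carbons, C1 (between the isobutyryl and C2 carbonyls) and C5 (alpha to C9) are their enolate partners, and the bridge C6–C7–C8 already ties C5 to C1, so both acylations are six-membered.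
4. Ring order, both in step 14: first the cyclohexanone ring C1–C8–C7–C6–C5–C9 (C1 to C9, cold), then the trione ring (C5 to C4, through an acylketene released on heating).
5. Chain assembly: C1 isobutyrylation (keto ester dianion) <= C2–C3 Claisen-type coupling (Weinreb amide + ester enolate) <= C5=C6 olefination and conjugate reduction <= C7 by Evans alkylation <= 3,3-dimethylglutaric anhydride (C8 with both arms).

Key step: step 14

Remark: the target is an enolised 1,3-diketone whose enol tautomers interconvert, so the route delivers this tautomeric system, written as the given enol; a centre without descriptor in a SMILES is an intended epimer mixture.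

**Route**

Step 1
Reactants: 1 3,3-dimethylglutaric anhydride; 2 N,O-dimethylhydroxylamine hydrochloride
Product: 3 5-[methoxy(methyl)amino]-3,3-dimethyl-5-oxopentanoic acid
Conditions: pyridine (2.2 equiv), CH2Cl2, 0 °C to rt
Reagents that add atoms: N,O-dimethylhydroxylamine hydrochloride (2), CNOC.Cl
Why: Aminolysis of a cyclic anhydride; the two carbonyl groups of 1 are equivalent, so a single amide acid should form, with the two arms of the future C8 carbon differentiated as Weinreb amide (later C2) and free acid (later C6).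

Step 2
Reactants: 3 5-[methoxy(methyl)amino]-3,3-dimethyl-5-oxopentanoic acid; 4 (R)-4-benzyl-1,3-oxazolidin-2-one
Product: 6 5-[(4R)-4-benzyl-2-oxo-1,3-oxazolidin-3-yl]-N-methoxy-N,3,3-trimethyl-5-oxopentanamide, via mixed pivalic anhydride 5 (not isolated)
Conditions: t-BuCOCl, Et3N, THF, −20 °C; then 4, LiCl, −20 °C to rt
Reagents that add atoms: (R)-4-benzyl-1,3-oxazolidin-2-one (4), O=C1N[C@H](Cc2ccccc2)CO1
Why: N-Acylation of the oxazolidinone through a mixed anhydride; the nitrogen should attack the less hindered, non-pivaloyl carbonyl, and the Weinreb amide is not touched.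

Step 3
Reactants: 6 5-[(4R)-4-benzyl-2-oxo-1,3-oxazolidin-3-yl]-N-methoxy-N,3,3-trimethyl-5-oxopentanamide; 7 1-bromo-3-methylbut-2-ene (prenyl bromide)
Product: 8 (4R)-4-[(4R)-4-benzyl-2-oxo-1,3-oxazolidine-3-carbonyl]-N-methoxy-N,3,3,7-tetramethyloct-6-enamide
Conditions: NaN(SiMe3)2 (1.1 equiv), THF, −78 °C; then 7 (3 equiv), −78 to −40 °C
Reagents that add atoms: 1-bromo-3-methylbut-2-ene (7), CC(C)=CCBr
Why: Evans asymmetric alkylation; the chelated Z-sodium enolate should be alkylated by the allylic bromide on the face opposite the benzyl group, setting the new centre (C7 of the target) as 4R, while the less acidic Weinreb amide alpha-hydrogens stay.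

Step 4
Reactants: 8 (4R)-4-[(4R)-4-benzyl-2-oxo-1,3-oxazolidine-3-carbonyl]-N-methoxy-N,3,3,7-tetramethyloct-6-enamide
Product: 9 (4R)-4-(hydroxymethyl)-N-methoxy-N,3,3,7-tetramethyloct-6-enamide
Conditions: NaBH4 (4 equiv), THF/H2O (4:1), 0 °C to rt
Reagents that add atoms: none
Why: Reductive removal of the auxiliary; borohydride should reduce the activated exocyclic imide carbonyl to the primary alcohol while the Weinreb amide and the alkene do not react, and the stereocentre is not involved.

Step 5
Reactants: 9 (4R)-4-(hydroxymethyl)-N-methoxy-N,3,3,7-tetramethyloct-6-enamide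
Product: 10 (4R)-4-formyl-N-methoxy-N,3,3,7-tetramethyloct-6-enamide
Conditions: Dess–Martin periodinane, NaHCO3, CH2Cl2, 0 °C to rt
Reagents that add atoms: none
Why: Dess–Martin oxidation under buffered conditions should give the aldehyde without epimerisation of the alpha-centre, which is shielded by the neighbouring quaternary carbon.

Step 6
Reactants: 11 triethyl phosphonoacetate; 7 1-bromo-3-methylbut-2-ene (prenyl bromide)
Product: 12 ethyl 2-(diethoxyphosphoryl)-5-methylhex-4-enoate
Conditions: NaH (1.0 equiv), THF, 0 °C; then 7 (1.0 equiv), 0 °C to rt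
Reagents that add atoms: 1-bromo-3-methylbut-2-ene (7), CC(C)=CCBr
Why: C-Alkylation (SN2) of the stabilised phosphonoacetate anion with an allylic bromide.

Step 7
Reactants: 10 (4R)-4-formyl-N-methoxy-N,3,3,7-tetramethyloct-6-enamide; 12 ethyl 2-(diethoxyphosphoryl)-5-methylhex-4-enoate
Product: 13 ethyl (4S)-4-{4-[methoxy(methyl)amino]-2-methyl-4-oxobutan-2-yl}-7-methyl-2-(3-methylbut-2-en-1-yl)octa-2,6-dienoate
Conditions: 12 (1.3 equiv), NaH (1.2 equiv), THF, 0 °C; then 10, 0 to 40 °C
Reagents that add atoms: ethyl 2-(diethoxyphosphoryl)-5-methylhex-4-enoate (12), CCOC(=O)C(CC=C(C)C)P(=O)(OCC)OCC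
Why: Horner–Wadsworth–Emmons olefination forms C5=C6 with the prenyl group already on C5, so that no C5 enolate has to be made later next to the electrophilic Weinreb amide; the alkene geometry is irrelevant because the alkene is reduced in step 8.

Step 8
Reactants: 13 ethyl (4S)-4-{4-[methoxy(methyl)amino]-2-methyl-4-oxobutan-2-yl}-7-methyl-2-(3-methylbut-2-en-1-yl)octa-2,6-dienoate
Product: 14 ethyl (2RS,4S)-4-{4-[methoxy(methyl)amino]-2-methyl-4-oxobutan-2-yl}-7-methyl-2-(3-methylbut-2-en-1-yl)oct-6-enoate
Conditions: [1,3-bis(2,6-diisopropylphenyl)imidazol-2-ylidene]copper chloride, (IPr)CuCl (5 mol%), NaOt-Bu (10 mol%), MeSiH(OEt)2 (3 equiv), t-BuOH (3 equiv), PhMe, rt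
Reagents that add atoms: none
Why: Conjugate reduction by a monovalent copper hydride (hydride from the silane to C6, proton from t-BuOH to C5) should leave the trisubstituted alkenes and the Weinreb amide alone; C5 forms as an epimer mixture, which is harmless because C5 becomes sp2 again in step 14.

Step 9
Reactants: 14 ethyl (2RS,4S)-4-{4-[methoxy(methyl)amino]-2-methyl-4-oxobutan-2-yl}-7-methyl-2-(3-methylbut-2-en-1-yl)oct-6-enoate; 15 lithium hydroxide
Product: 16 (2RS,4S)-4-{4-[methoxy(methyl)amino]-2-methyl-4-oxobutan-2-yl}-7-methyl-2-(3-methylbut-2-en-1-yl)oct-6-enoic acid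
Conditions: LiOH·H2O, THF/MeOH/H2O (3:1:1), 45 °C; then 1 M HCl, 0 °C
Reagents that add atoms: lithium hydroxide (15), [Li+].[OH-]
Why: Saponification of the ethyl ester, with the Weinreb amide much slower to hydrolyse; the carboxylate masks C9 and protects the C5 hydrogen during the enolate chemistry of steps 11 and 12.

Step 10
Reactants: 17 tert-butyl acetate; 7 1-bromo-3-methylbut-2-ene (prenyl bromide)
Product: 18 tert-butyl 5-methylhex-4-enoate
Conditions: LiN(i-Pr)2 (1.05 equiv), THF, −78 °C; then 7, −78 to 0 °C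
Reagents that add atoms: 1-bromo-3-methylbut-2-ene (7), CC(C)=CCBr
Why: Alkylation of the lithium enolate of tert-butyl acetate with an allylic bromide.

Step 11
Reactants: 16 (2RS,4S)-4-{4-[methoxy(methyl)amino]-2-methyl-4-oxobutan-2-yl}-7-methyl-2-(3-methylbut-2-en-1-yl)oct-6-enoic acid; 18 tert-butyl 5-methylhex-4-enoate
Product: 19 (4S)-9-tert-butoxy-5,5-dimethyl-2,4,8-tris(3-methylbut-2-en-1-yl)-7,9-dioxononanoic acid
Conditions: 18 (4 equiv), LiN(i-Pr)2 (4.2 equiv), THF, −78 °C; then 16, −78 to 0 °C; then aq. HCl (pH 3), 0 °C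
Reagents that add atoms: tert-butyl 5-methylhex-4-enoate (18), CC(C)=CCCC(=O)OC(C)(C)C
Why: Claisen-type acylation of an ester enolate by a Weinreb amide; the chelated tetrahedral adduct should prevent double addition, the carboxylate of 16 is a spectator, and C3 forms as an epimer mixture that becomes sp2 in step 14.

Step 12
Reactants: 19 (4S)-9-tert-butoxy-5,5-dimethyl-2,4,8-tris(3-methylbut-2-en-1-yl)-7,9-dioxononanoic acid; 20 N-methoxy-N,2-dimethylpropanamide
Product: 21 (4S)-9-tert-butoxy-5,5-dimethyl-6-(2-methylpropanoyl)-2,4,8-tris(3-methylbut-2-en-1-yl)-7,9-dioxononanoic acid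
Conditions: LiN(i-Pr)2 (3.3 equiv), THF, −78 to 0 °C; then 20 (1.5 equiv), −78 to 0 °C; then aq. HCl (pH 3), 0 °C
Reagents that add atoms: N-methoxy-N,2-dimethylpropanamide (20), CC(C)C(=O)N(C)OC
Why: Gamma-acylation of a beta-keto ester dianion; after the acid and the C3 hydrogen, the third equivalent of base removes a C1 hydrogen, and this most nucleophilic carbon should be acylated by the Weinreb amide to give the 3,5-dioxo ester, while the carboxylate alpha-hydrogen stays.

Step 13
Reactants: 21 (4S)-9-tert-butoxy-5,5-dimethyl-6-(2-methylpropanoyl)-2,4,8-tris(3-methylbut-2-en-1-yl)-7,9-dioxononanoic acid; 22 pentafluorophenol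
Product: 23 9-tert-butyl 1-(pentafluorophenyl) (4S)-5,5-dimethyl-6-(2-methylpropanoyl)-2,4,8-tris(3-methylbut-2-en-1-yl)-7-oxononanedioate
Conditions: N,N'-dicyclohexylcarbodiimide (1.1 equiv), 22 (1.2 equiv), EtOAc, 0 °C to rt
Reagents that add atoms: pentafluorophenol (22), Oc1c(F)c(F)c(F)c(F)c1F
Why: Carbodiimide esterification should give the isolable active ester; without added base the carbon acids of the tricarbonyl unit are not acylated.

Step 14
Reactants: 23 9-tert-butyl 1-(pentafluorophenyl) (4S)-5,5-dimethyl-6-(2-methylpropanoyl)-2,4,8-tris(3-methylbut-2-en-1-yl)-7-oxononanedioate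
Product: 26 (1R,5R,7S)-4-hydroxy-8,8-dimethyl-3,5,7-tris(3-methylbut-2-en-1-yl)-1-(2-methylpropanoyl)bicyclo[3.3.1]non-3-ene-2,9-dione, via cyclohexanone keto ester 24 (not isolated), via acylketene 25 (not isolated)
Conditions: KH (2.2 equiv), THF (5 mM), −20 to 0 °C; then AcOH (2.4 equiv), PhMe, 110 °C with distillation of THF and t-BuOH
Reagents that add atoms: none
Why: Proposed new method: KH turns the 3,5-dioxo ester of 23 into its dianion, whose last-formed and most nucleophilic carbon C1 attacks the active-ester carbonyl C9 in a 6-(enolexo)-exo-trig closure of the cyclohexanone ring C1–C8–C7–C6–C5–C9 (24), and after neutralisation, heating makes the tert-butyl beta-keto ester expel tert-butanol to the acylketene 25 (C3=C4=O), which is attacked by the C5 carbon of the C9 ketone enol in a 6-(enolendo)-exo-dig closure of the trione ring C1–C2–C3–C4–C5–C9. The closest known reaction types are the Dieckmann and phloroglucinol-type Claisen cyclisations of polycarbonyl dianions for the first bond and, for the second, the ring-closing half of the Effenberger cyclization (a beta-keto acyl electrophile acylating the alpha'-carbon of a 2-acylcyclohexanone) combined with the thermal release of acylketenes from tert-butyl beta-keto esters. C1 is set in the first closure by C7: in the chair-like transition state the C7 prenyl group is equatorial, the smaller isobutyryl group should accept the equatorial site wedged between the two C8 methyl groups and the C9 oxygen, and the bulkier keto ester arm the axial site syn to H-7, which is the arrangement of the target. C5 is then fixed by the geometry of the bridge, since the acylketene hangs from the axial arm and can reach only one face of the planar C5 enol, and all epimers of 23 at C1, C3 and C5 converge because these carbons pass through enolate, ketene or enol stages. The step needs C- before O-acylation and C1–C9 before C4–C5: in the cold stage every alternative O- or C-acylation would close an eight-membered or larger ring, the tert-butyl ester stays inert until heated so that no pyranone can form while C1 still bears hydrogen, and at 110 °C any enol lactone from O-capture is an enol ester that can return to 25 whereas C-acylation gives the stable enolised diketone irreversibly.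

**Compound list**

1 | 3,3-dimethylglutaric anhydride | O=C1CC(C)(C)CC(=O)O1 | starting material
2 | N,O-dimethylhydroxylamine hydrochloride | CNOC.Cl | starting material
3 | 5-[methoxy(methyl)amino]-3,3-dimethyl-5-oxopentanoic acid | CON(C)C(=O)CC(C)(C)CC(=O)O | intermediate
4 | (R)-4-benzyl-1,3-oxazolidin-2-one | O=C1N[C@H](Cc2ccccc2)CO1 | starting material
5 | 5-[methoxy(methyl)amino]-3,3-dimethyl-5-oxopentanoic pivalic anhydride | CON(C)C(=O)CC(C)(C)CC(=O)OC(=O)C(C)(C)C | intermediate
6 | 5-[(4R)-4-benzyl-2-oxo-1,3-oxazolidin-3-yl]-N-methoxy-N,3,3-trimethyl-5-oxopentanamide | CON(C)C(=O)CC(C)(C)CC(=O)N1[C@H](Cc2ccccc2)COC1=O | intermediate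
7 | 1-bromo-3-methylbut-2-ene (prenyl bromide) | CC(C)=CCBr | starting material
8 | (4R)-4-[(4R)-4-benzyl-2-oxo-1,3-oxazolidine-3-carbonyl]-N-methoxy-N,3,3,7-tetramethyloct-6-enamide | CON(C)C(=O)CC(C)(C)[C@@H](CC=C(C)C)C(=O)N1[C@H](Cc2ccccc2)COC1=O | intermediate
9 | (4R)-4-(hydroxymethyl)-N-methoxy-N,3,3,7-tetramethyloct-6-enamide | CON(C)C(=O)CC(C)(C)[C@@H](CC=C(C)C)CO | intermediate
10 | (4R)-4-formyl-N-methoxy-N,3,3,7-tetramethyloct-6-enamide | CON(C)C(=O)CC(C)(C)[C@@H](CC=C(C)C)C=O | intermediate
11 | triethyl phosphonoacetate | CCOC(=O)CP(=O)(OCC)OCC | starting material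
12 | ethyl 2-(diethoxyphosphoryl)-5-methylhex-4-enoate (racemic) | CCOC(=O)C(CC=C(C)C)P(=O)(OCC)OCC | intermediate
13 | ethyl (4S)-4-{4-[methoxy(methyl)amino]-2-methyl-4-oxobutan-2-yl}-7-methyl-2-(3-methylbut-2-en-1-yl)octa-2,6-dienoate (2E/2Z mixture) | CCOC(=O)C(CC=C(C)C)=C[C@H](CC=C(C)C)C(C)(C)CC(=O)N(C)OC | intermediate
14 | ethyl (2RS,4S)-4-{4-[methoxy(methyl)amino]-2-methyl-4-oxobutan-2-yl}-7-methyl-2-(3-methylbut-2-en-1-yl)oct-6-enoate | CCOC(=O)C(CC=C(C)C)C[C@H](CC=C(C)C)C(C)(C)CC(=O)N(C)OC | intermediate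
15 | lithium hydroxide | [Li+].[OH-] | starting material
16 | (2RS,4S)-4-{4-[methoxy(methyl)amino]-2-methyl-4-oxobutan-2-yl}-7-methyl-2-(3-methylbut-2-en-1-yl)oct-6-enoic acid | OC(=O)C(CC=C(C)C)C[C@H](CC=C(C)C)C(C)(C)CC(=O)N(C)OC | intermediate
17 | tert-butyl acetate | CC(=O)OC(C)(C)C | starting material
18 | tert-butyl 5-methylhex-4-enoate | CC(C)=CCCC(=O)OC(C)(C)C | intermediate
19 | (4S)-9-tert-butoxy-5,5-dimethyl-2,4,8-tris(3-methylbut-2-en-1-yl)-7,9-dioxononanoic acid (2RS,8RS) | OC(=O)C(CC=C(C)C)C[C@H](CC=C(C)C)C(C)(C)CC(=O)C(CC=C(C)C)C(=O)OC(C)(C)C | intermediate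
20 | N-methoxy-N,2-dimethylpropanamide | CC(C)C(=O)N(C)OC | starting material
21 | (4S)-9-tert-butoxy-5,5-dimethyl-6-(2-methylpropanoyl)-2,4,8-tris(3-methylbut-2-en-1-yl)-7,9-dioxononanoic acid (2RS,6RS,8RS; keto and enol forms) | OC(=O)C(CC=C(C)C)C[C@H](CC=C(C)C)C(C)(C)C(C(=O)C(C)C)C(=O)C(CC=C(C)C)C(=O)OC(C)(C)C | intermediate
22 | pentafluorophenol | Oc1c(F)c(F)c(F)c(F)c1F | starting material
23 | 9-tert-butyl 1-(pentafluorophenyl) (4S)-5,5-dimethyl-6-(2-methylpropanoyl)-2,4,8-tris(3-methylbut-2-en-1-yl)-7-oxononanedioate (2RS,6RS,8RS) | O=C(Oc1c(F)c(F)c(F)c(F)c1F)C(CC=C(C)C)C[C@H](CC=C(C)C)C(C)(C)C(C(=O)C(C)C)C(=O)C(CC=C(C)C)C(=O)OC(C)(C)C | intermediate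
24 | tert-butyl 3-[(1S,5S)-6,6-dimethyl-3,5-bis(3-methylbut-2-en-1-yl)-1-(2-methylpropanoyl)-2-oxocyclohexyl]-2-(3-methylbut-2-en-1-yl)-3-oxopropanoate (epimers at ring C3 and side-chain C2) | CC(C)C(=O)[C@]1(C(=O)C(CC=C(C)C)C(=O)OC(C)(C)C)C(=O)C(CC=C(C)C)C[C@H](CC=C(C)C)C1(C)C | intermediate
25 | 2-{[(1S,5S)-6,6-dimethyl-3,5-bis(3-methylbut-2-en-1-yl)-1-(2-methylpropanoyl)-2-oxocyclohexyl]carbonyl}-5-methylhexa-1,4-dien-1-one | CC(C)C(=O)[C@]1(C(=O)C(CC=C(C)C)=C=O)C(=O)C(CC=C(C)C)C[C@H](CC=C(C)C)C1(C)C | intermediate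
26 | (1R,5R,7S)-4-hydroxy-8,8-dimethyl-3,5,7-tris(3-methylbut-2-en-1-yl)-1-(2-methylpropanoyl)bicyclo[3.3.1]non-3-ene-2,9-dione | CC(C)=CCC1=C(O)[C@@]2(CC=C(C)C)C[C@H](CC=C(C)C)C(C)(C)[C@@](C(=O)C(C)C)(C1=O)C2=O | target

**Step count**

Total: 14 steps. Longest linear sequence: 12 steps (1–5, 7–9, 11–14); steps 6 and 10 make the side reagents 12 and 18.

**Steps most likely to fail**

1. Step 14.
- What may go wrong: the C1 carbanion, flanked by the C8 quaternary carbon, may add to the active ester so slowly that intermolecular acylation takes over. Facial selectivity at C1 may be low, and the minor C1 epimer would lead to the C7-epimeric bicycle. During heating, the acylketene may be captured at oxygen, or the triacylmethane centre of 24 may be cleaved by acyl transfer before C5 is acylated.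
- Fallback: the same two bonds made in separate operations by known reactions, setting out from 23 and returning at 26. The cold stage alone (KH, THF, then AcOH and aqueous work-up) should give the isolated cyclohexanone keto ester 24 by a Dieckmann-type C-acylation. TMSOTf and 2,6-lutidine in CH2Cl2 at 0 °C should exchange the tert-butyl ester for the trimethylsilyl ester, trimethylsilyl 3-[(1S,5S)-6,6-dimethyl-3,5-bis(3-methylbut-2-en-1-yl)-1-(2-methylpropanoyl)-2-oxocyclohexyl]-2-(3-methylbut-2-en-1-yl)-3-oxopropanoate F1. Oxalyl chloride with catalytic DMF should convert F1 into the beta-keto acid chloride, 3-[(1S,5S)-6,6-dimethyl-3,5-bis(3-methylbut-2-en-1-yl)-1-(2-methylpropanoyl)-2-oxocyclohexyl]-2-(3-methylbut-2-en-1-yl)-3-oxopropanoyl chloride F2. On warming from −20 °C to rt in CH2Cl2, F2 should acylate the C5 enol carbon, which is the ring-closing event of an Effenberger cyclization (KOH, BnEt3NCl work-up), to give 26.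

2. Step 12.
- What may go wrong: acylation of the neopentyl-type C1 carbanion by the hindered Weinreb amide may be slower than proton transfer, returning 19 or giving O-acylated material.
- Fallback: aldol addition then oxidation, setting out from 19 and returning at 21. The same trianion (LiN(i-Pr)2, THF, −78 °C) should add to isobutyraldehyde at C1 to give the hydroxy keto ester, (4S)-9-tert-butoxy-6-(1-hydroxy-2-methylpropyl)-5,5-dimethyl-2,4,8-tris(3-methylbut-2-en-1-yl)-7,9-dioxononanoic acid F3, as a diastereomer mixture. Dess–Martin oxidation of F3 should give 21.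

3. Step 7.
- What may go wrong: olefination between the alpha-branched phosphonate anion and the neopentyl-type aldehyde may be sluggish, and over the long reaction time enolisation may erode the C7 centre of 10 or deconjugate 13.
- Fallback: Knoevenagel route through Meldrum's acid, setting out from 10 and returning at 16 (it replaces steps 7–9). Condensation of 10 with Meldrum's acid under in situ transfer hydrogenation (Hantzsch ester, L-proline cat., EtOH, rt) should give the monoalkyl Meldrum's acid, (4S)-4-[(2,2-dimethyl-4,6-dioxo-1,3-dioxan-5-yl)methyl]-N-methoxy-N,3,3,7-tetramethyloct-6-enamide F4. C-Alkylation with 7 (K2CO3, DMF) should give (4S)-4-{[2,2-dimethyl-5-(3-methylbut-2-en-1-yl)-4,6-dioxo-1,3-dioxan-5-yl]methyl}-N-methoxy-N,3,3,7-tetramethyloct-6-enamide F5. Hydrolysis (LiOH, THF/H2O; then HCl) and decarboxylation (PhMe, 110 °C) of F5 should give 16; the stabilised Meldrum's acid anion does not attack the Weinreb amide.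

Further compounds
F1 | step 14 | trimethylsilyl 3-[(1S,5S)-6,6-dimethyl-3,5-bis(3-methylbut-2-en-1-yl)-1-(2-methylpropanoyl)-2-oxocyclohexyl]-2-(3-methylbut-2-en-1-yl)-3-oxopropanoate | CC(C)C(=O)[C@]1(C(=O)C(CC=C(C)C)C(=O)O[Si](C)(C)C)C(=O)C(CC=C(C)C)C[C@H](CC=C(C)C)C1(C)C
F2 | step 14 | 3-[(1S,5S)-6,6-dimethyl-3,5-bis(3-methylbut-2-en-1-yl)-1-(2-methylpropanoyl)-2-oxocyclohexyl]-2-(3-methylbut-2-en-1-yl)-3-oxopropanoyl chloride | CC(C)C(=O)[C@]1(C(=O)C(CC=C(C)C)C(Cl)=O)C(=O)C(CC=C(C)C)C[C@H](CC=C(C)C)C1(C)C
F3 | step 12 | (4S)-9-tert-butoxy-6-(1-hydroxy-2-methylpropyl)-5,5-dimethyl-2,4,8-tris(3-methylbut-2-en-1-yl)-7,9-dioxononanoic acid | OC(=O)C(CC=C(C)C)C[C@H](CC=C(C)C)C(C)(C)C(C(O)C(C)C)C(=O)C(CC=C(C)C)C(=O)OC(C)(C)C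
F4 | step 7 | (4S)-4-[(2,2-dimethyl-4,6-dioxo-1,3-dioxan-5-yl)methyl]-N-methoxy-N,3,3,7-tetramethyloct-6-enamide | CON(C)C(=O)CC(C)(C)[C@@H](CC=C(C)C)CC1C(=O)OC(C)(C)OC1=O
F5 | step 7 | (4S)-4-{[2,2-dimethyl-5-(3-methylbut-2-en-1-yl)-4,6-dioxo-1,3-dioxan-5-yl]methyl}-N-methoxy-N,3,3,7-tetramethyloct-6-enamide | CON(C)C(=O)CC(C)(C)[C@@H](CC=C(C)C)CC1(CC=C(C)C)C(=O)OC(C)(C)OC1=O
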